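**Retrosynthetic overview**
1. 18 ⇐ 17 ⇐ 16 (acetylation of the C4 hydroxyl, fluoride desilylation); 16 ⇐ spiro-epoxide 12 + aryl Grignard reagent 15 (benzylic CH2–aryl bond; the C4–O bond is never broken).
2. 12 ⇐ triol 7 (the two primary alcohols are told apart through the 1,2-acetonide) ⇐ bicyclic lactol 6 (NaBH4).
3. 6 ⇐ enal 1 + dihydroxyacetone 3 (one of the two monomer units of dimer 2): one amine-catalysed domino oxa-Michael/aldol/hemiacetalisation makes O1–C2 and C3–C4 and sets C2, C3 and C4.
4. Enabling feature: C9, the carbon of the C3 CH2OH group, stands 1,3 to both oxygen-bearing ring carbons C2 and C4, so at the aldehyde level it is the acceptor for an oxa-Michael addition and the enamine donor for an aldol addition onto a C4 ketone; the CH2OH on C3 and the CH2 on C4 are cis on the oxolane, so a temporary cis-fused lactol ring (furo[3,4-c]furan) can lock C4.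
5. Ring order: oxolane ring A, then lactol ring B (both in step 1; ring B is opened in step 2); the dioxolane (steps 3 to 5) and the oxirane (steps 6 to 8) are temporary.

Key step: step 1

Remark on locants: the target oxolane locants are used for all compounds (O1, C2 aryl, C3 CH2OH, C4 OAc/benzyl, C5; C9 is the carbon of the C3 CH2OH group, C7' the CH2 on C4); in these locants the target is (2S,3R,4S).
Assumption: the (S)-catalyst is taken to follow the usual shielding model of its iminium ions (attack anti to the C(Ph)2OSiMe3 group), which leads to 2S; the (R)-catalyst would serve if the opposite sense were found.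

**Step 1**
Reactants: 1 (E)-3-(3,4-dimethoxyphenyl)prop-2-enal; 2 1,3-dihydroxyacetone dimer
Product: 6 (3aS,6S,6aR)-6-(3,4-dimethoxyphenyl)tetrahydro-1H,3H-furo[3,4-c]furan-1,3a(4H)-diol (bicyclic lactol; anomeric mixture), via dihydroxyacetone 3 (not isolated), via oxa-Michael adduct 4 (not isolated), via hydroxy aldehyde 5 (not isolated)
Conditions: 2 (1.0 equiv, two monomer equivalents), (S)-2-[diphenyl(trimethylsilyloxy)methyl]pyrrolidine (20 mol %), PhCO2H (20 mol %), CHCl3, rt
Reagents that add atoms: none
Why: Dimer 2 dissociates into two molecules of 3, one of which is consumed per molecule of 1; the secondary amine condenses with 1 to an iminium ion, a hydroxyl of 3 adds to its β-carbon (oxa-Michael, O1–C2), the enamine so formed adds to the ketone carbonyl (intramolecular aldol, C3–C4), and hydrolysis releases 5, whose cis CH2OH and CHO groups close to lactol 6. The closest known reaction type is the diarylprolinol silyl ether-catalysed domino oxa-Michael/aldol/hemiacetalisation of enals with dihydroxyacetone dimer, which gives this furo[3,4-c]furan lactol skeleton. Ring A (the oxolane kept in the target) closes by a 5-exo-trig (enolexo) aldol addition and ring B (the temporary lactol) by 5-exo-trig addition of the hydroxyl to the formyl group. C2 is set by the catalyst, whose C(Ph)2OSiMe3 group blocks one face of the s-trans (E)-iminium ion so that oxygen adds to the open face and should give 2S; C3 is relayed from C2 (formyl trans to aryl, and epimerisable through the enamine); C4 is fixed by the lactol, since only the aldol isomer with CH2OH cis to CHO can form the cis-fused bicycle and the reversible oxa-Michael and aldol steps drain into it; the anomeric carbon is not controlled and is erased in step 2. The step needs 1,4-addition of a weak oxygen nucleophile in preference to acetal formation and to self-aldolisation of 3, and a C4 configuration that an unlocked aldol addition need not favour; iminium activation with PhCO2H as cocatalyst should secure the first and the hemiacetal sink the second.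

**Step 2**
Reactants: 6 bicyclic lactol
Product: 7 (3R,4R,5S)-5-(3,4-dimethoxyphenyl)-3,4-bis(hydroxymethyl)oxolan-3-ol
Conditions: NaBH4, MeOH, 0 °C
Reagents that add atoms: none
Why: Borohydride reduction of the open hydroxy-aldehyde tautomer of the lactol should outrun retro-aldol cleavage, removes the uncontrolled anomeric centre and leaves C2, C3 and C4 untouched.

**Step 3**
Reactants: 7 triol
Product: 8 [(5S,8S,9R)-8-(3,4-dimethoxyphenyl)-2,2-dimethyl-1,3,7-trioxaspiro[4.4]nonan-9-yl]methanol
Conditions: Me2C(OMe)2, pyridinium p-toluenesulfonate (cat.), acetone, rt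
Reagents that add atoms: 2,2-dimethoxypropane COC(C)(C)OC
Why: Acid-catalysed transketalisation under equilibrating conditions (acetonide protection) should select the five-membered dioxolane across the tertiary/primary 1,2-diol over the trans-fused dioxane or a seven-membered ketal, so that only the C9 hydroxyl stays free.

**Step 4**
Reactants: 8 acetonide alcohol
Product: 9 tert-butyl{[(5S,8S,9R)-8-(3,4-dimethoxyphenyl)-2,2-dimethyl-1,3,7-trioxaspiro[4.4]nonan-9-yl]methoxy}diphenylsilane
Conditions: t-BuPh2SiCl, imidazole, DMF, rt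
Reagents that add atoms: tert-butyl(chloro)diphenylsilane CC(C)(C)[Si](Cl)(c1ccccc1)c1ccccc1
Why: Silyl ether formation at the single free primary alcohol installs a group that survives dilute acid, NaH, Grignard reagents and acylation and, unlike a benzyl ether, needs no hydrogenolysis next to the benzylic ring ether.

**Step 5**
Reactants: 9 silyl ether acetonide
Product: 10 (3R,4R,5S)-4-{[tert-butyl(diphenyl)silyl]oxymethyl}-5-(3,4-dimethoxyphenyl)-3-(hydroxymethyl)oxolan-3-ol
Conditions: AcOH–H2O (4:1), 40 °C
Reagents that add atoms: none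
Why: Aqueous acid hydrolysis of the ketal frees the 1,2-diol, while the tert-butyldiphenylsilyl ether and the benzylic ring ether should be stable to dilute acetic acid.

**Step 6**
Reactants: 10 diol
Product: 12 tert-butyl{[(3R,6S,7R)-6-(3,4-dimethoxyphenyl)-1,5-dioxaspiro[2.4]heptan-7-yl]methoxy}diphenylsilane, via monotosylate 11 (not isolated)
Conditions: NaH (2.2 equiv), 1-(p-tolylsulfonyl)imidazole (1.1 equiv), THF, 0 °C to rt
Reagents that add atoms: none
Why: Sulfonylation of the primary alkoxide followed by 3-exo-tet displacement by the tertiary alkoxide (one-pot diol-to-epoxide conversion, intramolecular Williamson reaction) gives the spiro-oxirane with retention at C4 because the C4–O bond is never broken, and the silylated C9 oxygen cannot close a competing bicyclic ether.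

**Step 7**
Reactants: 13 4-bromo-2-methoxyphenol
Product: 14 (4-bromo-2-methoxyphenoxy)(tert-butyl)dimethylsilane
Conditions: t-BuMe2SiCl, imidazole, DMF, rt
Reagents that add atoms: tert-butyl(chloro)dimethylsilane CC(C)(C)[Si](C)(C)Cl
Why: Silyl ether formation masks the acidic phenol so that the aryl bromide can be converted into a Grignard reagent.

**Step 8**
Reactants: 12 spiro-epoxide; 14 aryl bromide
Product: 16 (3S,4R,5S)-3-{[4-(tert-butyldimethylsilyloxy)-3-methoxyphenyl]methyl}-4-{[tert-butyl(diphenyl)silyl]oxymethyl}-5-(3,4-dimethoxyphenyl)oxolan-3-ol, via arylmagnesium bromide 15 (not isolated)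
Conditions: Mg, THF, 40 °C; then CuI (10 mol %), 12, THF, −40 to 0 °C; aqueous work-up
Reagents that add atoms: none
Why: Magnesium insertion gives the aryl Grignard reagent, and copper-catalysed SN2 opening of the 2,2-disubstituted epoxide at its unsubstituted CH2 terminus (organocuprate epoxide opening) forms the benzylic C–aryl bond without touching the C4–O bond, so the C4 configuration is carried over unchanged.

**Step 9**
Reactants: 16 tertiary alcohol
Product: 17 (3S,4R,5S)-3-{[4-(tert-butyldimethylsilyloxy)-3-methoxyphenyl]methyl}-4-{[tert-butyl(diphenyl)silyl]oxymethyl}-5-(3,4-dimethoxyphenyl)oxolan-3-yl acetate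
Conditions: Ac2O, 4-(dimethylamino)pyridine, Et3N, CH2Cl2, 40 °C
Reagents that add atoms: acetic anhydride CC(=O)OC(C)=O
Why: Nucleophilic catalysis (Steglich-type acylation through the N-acetylpyridinium ion) should acetylate the only free hydroxyl, the tertiary one, with retention because only the O–H bond reacts.

**Step 10**
Reactants: 17 bis-silyl acetate
Product: 18 (3S,4R,5S)-5-(3,4-dimethoxyphenyl)-3-[(4-hydroxy-3-methoxyphenyl)methyl]-4-(hydroxymethyl)oxolan-3-yl acetate (target)
Conditions: Bu4NF, AcOH (1:1), THF, 0 °C to rt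
Reagents that add atoms: none
Why: Fluoride-mediated desilylation cleaves the aryl and the primary alkyl silyl ethers, and the acetic acid buffer keeps the liberated primary oxygen protonated, which, together with the trans arrangement of the C4 acetate and the C3 CH2OH group, should suppress 1,3-acyl migration and loss of the ester.

**Compound list**
1 | (E)-3-(3,4-dimethoxyphenyl)prop-2-enal | COc1ccc(/C=C/C=O)cc1OC | starting material
2 | 1,3-dihydroxyacetone dimer, 2,5-bis(hydroxymethyl)-1,4-dioxane-2,5-diol | OCC1(O)COC(O)(CO)CO1 | starting material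
3 | 1,3-dihydroxyacetone (monomer) | OCC(=O)CO | intermediate (not isolated)
4 | (3S)-3-(3,4-dimethoxyphenyl)-3-(3-hydroxy-2-oxopropoxy)propanal, oxa-Michael adduct (present as its catalyst-bound enamine, drawn as the free aldehyde) | O=CC[C@H](OCC(=O)CO)c1ccc(OC)c(OC)c1 | intermediate (not isolated)
5 | (2S,3R,4R)-2-(3,4-dimethoxyphenyl)-4-hydroxy-4-(hydroxymethyl)oxolane-3-carbaldehyde (aryl trans to CHO, tertiary OH trans to CHO) | OC[C@@]1(O)CO[C@H](c2ccc(OC)c(OC)c2)[C@H]1C=O | intermediate (not isolated)
6 | (3aS,6S,6aR)-6-(3,4-dimethoxyphenyl)tetrahydro-1H,3H-furo[3,4-c]furan-1,3a(4H)-diol, cis-fused lactol, anomeric mixture | OC1OC[C@@]2(O)CO[C@H](c3ccc(OC)c(OC)c3)[C@H]21 | intermediate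
7 | (3R,4R,5S)-5-(3,4-dimethoxyphenyl)-3,4-bis(hydroxymethyl)oxolan-3-ol | OC[C@@]1(O)CO[C@H](c2ccc(OC)c(OC)c2)[C@H]1CO | intermediate
8 | [(5S,8S,9R)-8-(3,4-dimethoxyphenyl)-2,2-dimethyl-1,3,7-trioxaspiro[4.4]nonan-9-yl]methanol | CC1(C)OC[C@@]2(O1)CO[C@H](c3ccc(OC)c(OC)c3)[C@H]2CO | intermediate
9 | tert-butyl{[(5S,8S,9R)-8-(3,4-dimethoxyphenyl)-2,2-dimethyl-1,3,7-trioxaspiro[4.4]nonan-9-yl]methoxy}diphenylsilane | CC1(C)OC[C@@]2(O1)CO[C@H](c3ccc(OC)c(OC)c3)[C@H]2CO[Si](c2ccccc2)(c2ccccc2)C(C)(C)C | intermediate
10 | (3R,4R,5S)-4-{[tert-butyl(diphenyl)silyl]oxymethyl}-5-(3,4-dimethoxyphenyl)-3-(hydroxymethyl)oxolan-3-ol | OC[C@@]1(O)CO[C@H](c2ccc(OC)c(OC)c2)[C@H]1CO[Si](c1ccccc1)(c1ccccc1)C(C)(C)C | intermediate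
11 | [(3S,4R,5S)-4-{[tert-butyl(diphenyl)silyl]oxymethyl}-5-(3,4-dimethoxyphenyl)-3-hydroxyoxolan-3-yl]methyl 4-methylbenzenesulfonate | Cc1ccc(cc1)S(=O)(=O)OC[C@@]1(O)CO[C@H](c2ccc(OC)c(OC)c2)[C@H]1CO[Si](c1ccccc1)(c1ccccc1)C(C)(C)C | intermediate (not isolated)
12 | tert-butyl{[(3R,6S,7R)-6-(3,4-dimethoxyphenyl)-1,5-dioxaspiro[2.4]heptan-7-yl]methoxy}diphenylsilane | C1[C@@]2(O1)CO[C@H](c3ccc(OC)c(OC)c3)[C@H]2CO[Si](c2ccccc2)(c2ccccc2)C(C)(C)C | intermediate
13 | 4-bromo-2-methoxyphenol | COc1cc(Br)ccc1O | starting material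
14 | (4-bromo-2-methoxyphenoxy)(tert-butyl)dimethylsilane | COc1cc(Br)ccc1O[Si](C)(C)C(C)(C)C | intermediate
15 | [4-(tert-butyldimethylsilyloxy)-3-methoxyphenyl]magnesium bromide | COc1cc([Mg]Br)ccc1O[Si](C)(C)C(C)(C)C | intermediate (not isolated)
16 | (3S,4R,5S)-3-{[4-(tert-butyldimethylsilyloxy)-3-methoxyphenyl]methyl}-4-{[tert-butyl(diphenyl)silyl]oxymethyl}-5-(3,4-dimethoxyphenyl)oxolan-3-ol | COc1cc(C[C@@]2(O)CO[C@H](c3ccc(OC)c(OC)c3)[C@H]2CO[Si](c2ccccc2)(c2ccccc2)C(C)(C)C)ccc1O[Si](C)(C)C(C)(C)C | intermediate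
17 | (3S,4R,5S)-3-{[4-(tert-butyldimethylsilyloxy)-3-methoxyphenyl]methyl}-4-{[tert-butyl(diphenyl)silyl]oxymethyl}-5-(3,4-dimethoxyphenyl)oxolan-3-yl acetate | COc1cc(C[C@@]2(OC(C)=O)CO[C@H](c3ccc(OC)c(OC)c3)[C@H]2CO[Si](c2ccccc2)(c2ccccc2)C(C)(C)C)ccc1O[Si](C)(C)C(C)(C)C | intermediate
18 | (3S,4R,5S)-5-(3,4-dimethoxyphenyl)-3-[(4-hydroxy-3-methoxyphenyl)methyl]-4-(hydroxymethyl)oxolan-3-yl acetate | COc1cc(C[C@@]2(OC(C)=O)CO[C@H](c3ccc(OC)c(OC)c3)[C@H]2CO)ccc1O | target

**Step count and risks**
Total step count: 10. Longest linear sequence: 9 steps (steps 1 to 6 and 8 to 10; step 7 is a one-step side branch).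

Steps most likely to fail:

Step 1. Process at risk: iminium formation from the electron-rich enal may be slow and the oxa-Michael addition at the electron-rich benzylic carbon is reversible, so conversion may stall or the enantiomeric purity may erode before the lactol sink is reached. Fallback: the C2 stereocentre is set by reagent-controlled epoxidation and the C3–C4 bond by radical cyclisation; it sets out from enal 1 and comes back to the route at diol 10, so that steps 2 to 5 are not needed. Reduction of 1 (NaBH4, CeCl3, MeOH) should give (E)-3-(3,4-dimethoxyphenyl)prop-2-en-1-ol F1. Sharpless asymmetric epoxidation (Ti(OiPr)4, L-(+)-diethyl tartrate, t-BuOOH, 4 Å sieves, CH2Cl2, −20 °C) should give [(2S,3S)-3-(3,4-dimethoxyphenyl)oxiran-2-yl]methanol F2. Ti(OiPr)4-mediated opening with prop-2-yn-1-ol at the benzylic carbon, with inversion, should give (2S,3R)-3-(3,4-dimethoxyphenyl)-3-(prop-2-yn-1-yloxy)propane-1,2-diol F3. Mitsunobu cyclodehydration (PPh3, diisopropyl azodicarboxylate, toluene) should give (S)-2-[(R)-(3,4-dimethoxyphenyl)(prop-2-yn-1-yloxy)methyl]oxirane F4. Cp2TiCl (trivalent titanium, made from Cp2TiCl2 and Zn dust in THF) should open the epoxide to the C3 radical, which cyclises 5-exo-dig onto the alkyne trans to the aryl group, a known entry to furanoid lignans, to give [(2S,3R)-2-(3,4-dimethoxyphenyl)-4-methylideneoxolan-3-yl]methanol F5. Silylation (t-BuPh2SiCl, imidazole) gives tert-butyl{[(2S,3R)-2-(3,4-dimethoxyphenyl)-4-methylideneoxolan-3-yl]methoxy}diphenylsilane F6. Dihydroxylation (OsO4 cat., N-methylmorpholine N-oxide, acetone–H2O) from the face anti to the C3 substituent should give diol 10.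

Step 8. Process at risk: the Lewis-acidic magnesium halide may trigger rearrangement of the spiro-epoxide to an aldehyde or its opening to a halohydrin faster than aryl transfer to the neopentyl-type CH2. Fallback: the aryl group is added to an aldehyde and the extra oxygen is removed by radical deoxygenation; it sets out from diol 10 and comes back at alcohol 16. Oxidation of the primary alcohol (TEMPO cat., PhI(OAc)2, CH2Cl2) should give (3S,4R,5S)-4-{[tert-butyl(diphenyl)silyl]oxymethyl}-5-(3,4-dimethoxyphenyl)-3-hydroxyoxolane-3-carbaldehyde F7. Addition of Grignard reagent 15 (excess, THF, −78 °C) should give the 1,2-diol F8 as a mixture of epimers at the new carbinol carbon, which does not matter. 1,1'-Thiocarbonyldiimidazole with 4-(dimethylamino)pyridine in toluene at 80 °C should give the spirocyclic thionocarbonate F9. Bu3SnH with azobisisobutyronitrile in toluene at 100 °C, followed by aqueous KF work-up, should cleave the benzylic C–O bond selectively (Barton–McCombie deoxygenation through the more stable benzylic radical) and release the tertiary alcohol 16.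

Step 9. Process at risk: acyl transfer to the hindered tertiary hydroxyl may be slow, and forcing it may bring ionisation, elimination or silyl loss. Fallback: steps 8 and 9 are telescoped by trapping the tertiary magnesium alkoxide before work-up; it sets out from epoxide 12 and Grignard reagent 15 and comes back at acetate 17. After the copper-catalysed opening is complete, excess Ac2O is added to the cold mixture, which should acylate the alkoxide directly; no new compound is made (F0).

**Further compounds**
F1 | step 1 | (E)-3-(3,4-dimethoxyphenyl)prop-2-en-1-ol | COc1ccc(/C=C/CO)cc1OC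
F2 | step 1 | [(2S,3S)-3-(3,4-dimethoxyphenyl)oxiran-2-yl]methanol | O1[C@@H](c2ccc(OC)c(OC)c2)[C@@H]1CO
F3 | step 1 | (2S,3R)-3-(3,4-dimethoxyphenyl)-3-(prop-2-yn-1-yloxy)propane-1,2-diol | C#CCO[C@H](c1ccc(OC)c(OC)c1)[C@@H](O)CO
F4 | step 1 | (S)-2-[(R)-(3,4-dimethoxyphenyl)(prop-2-yn-1-yloxy)methyl]oxirane | C#CCO[C@H](c1ccc(OC)c(OC)c1)[C@@H]1CO1
F5 | step 1 | [(2S,3R)-2-(3,4-dimethoxyphenyl)-4-methylideneoxolan-3-yl]methanol | C=C1CO[C@H](c2ccc(OC)c(OC)c2)[C@H]1CO
F6 | step 1 | tert-butyl{[(2S,3R)-2-(3,4-dimethoxyphenyl)-4-methylideneoxolan-3-yl]methoxy}diphenylsilane | C=C1CO[C@H](c2ccc(OC)c(OC)c2)[C@H]1CO[Si](c1ccccc1)(c1ccccc1)C(C)(C)C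
F7 | step 8 | (3S,4R,5S)-4-{[tert-butyl(diphenyl)silyl]oxymethyl}-5-(3,4-dimethoxyphenyl)-3-hydroxyoxolane-3-carbaldehyde | O=C[C@@]1(O)CO[C@H](c2ccc(OC)c(OC)c2)[C@H]1CO[Si](c1ccccc1)(c1ccccc1)C(C)(C)C
F8 | step 8 | (3S,4R,5S)-3-{[4-(tert-butyldimethylsilyloxy)-3-methoxyphenyl](hydroxy)methyl}-4-{[tert-butyl(diphenyl)silyl]oxymethyl}-5-(3,4-dimethoxyphenyl)oxolan-3-ol, epimer mixture at the carbinol carbon | COc1cc(C(O)[C@@]2(O)CO[C@H](c3ccc(OC)c(OC)c3)[C@H]2CO[Si](c2ccccc2)(c2ccccc2)C(C)(C)C)ccc1O[Si](C)(C)C(C)(C)C
F9 | step 8 | cyclic thionocarbonate of F8 (1,3-dioxolane-2-thione spiro-fused at C4 of the oxolane, aryl group on the dioxolane CH) | S=C1OC(c2ccc(O[Si](C)(C)C(C)(C)C)c(OC)c2)[C@@]2(O1)CO[C@H](c3ccc(OC)c(OC)c3)[C@H]2CO[Si](c2ccccc2)(c2ccccc2)C(C)(C)C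
F0 | step 9 | none | none
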